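Ring C (the third ring from the 2,4,6-trihydroxyphenoxy end) is built de novo, which avoids two more hindered aryl ether couplings. Its C1(OH)–C2(O–ring D)–C3(OH) edge is an aryloxymalonyl unit. Its C4(H)–C5(O–ring B)–C6(H) edge is a 3-aryloxyglutaconate. Both ring-C oxygens can therefore be attached beforehand, one at an sp3 carbon and one at an sp carbon. One double Claisen condensation then forms C3–C4 and C1–C6, closes ring C and joins AB to DEF. The precursors are a dibenzyl 3-(AB-oxy)glutaconate and a bis(2,4,6-trichlorophenyl) DEF-oxymalonate. The active esters acylate fast and release no alkoxide; the benzyl esters leave by hydrogenolysis before decarboxylation.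

Key step: step 13

Remark on stereochemistry: the target has no stereocentre and no configurationally stable axis, because every diaryl ether has one ring with two ortho hydrogens. It is achiral and has no enantiomer to select. The only stereo-elements in the route (axis of 8, alkene of 9, sp3 centres of 22) are transient.

Abbreviations:
- Rings are lettered A–F from the 2,4,6-trihydroxyphenoxy end.
- AB-oxy = 2,6-dimethoxy-4-(2,4,6-trimethoxyphenoxy)phenoxy.
- DEF-oxy = 3,5-dimethoxy-4-[3,5-dimethoxy-4-(3,4,5-trimethoxyphenoxy)phenoxy]phenoxy.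
- All compounds marked starting material are taken to be catalogue chemicals.

**AB phenol**

Step 1
Reactants: 1 2,4,6-trimethoxyphenol; 2 4-bromo-2,6-dimethoxybenzaldehyde
Product: 3 2,6-dimethoxy-4-(2,4,6-trimethoxyphenoxy)benzaldehyde (AB aldehyde)
Conditions: CuI (10 mol %), picolinic acid (20 mol %), K3PO4 (2 equiv), DMSO, 90 °C, Ar
Reagents that add atoms: none
Why: Ligand-accelerated Ullmann diaryl ether synthesis: the hindered but very electron-rich phenoxide of 1 meets a C–Br bond with two ortho hydrogens and a para-formyl activator, a pairing for which CuI/picolinic acid is established, and the non-enolisable aldehyde is inert to K3PO4.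

Step 2
Reactants: 3 AB aldehyde
Product: 5 2,6-dimethoxy-4-(2,4,6-trimethoxyphenoxy)phenol (AB-OH), via AB formate 4 (not isolated)
Conditions: mCPBA (1.2 equiv), CH2Cl2, 0 °C → rt; aq. Na2SO3/NaHCO3 wash; K2CO3 (20 mol %), MeOH, rt, Ar
Reagents that add atoms: mCPBA, OOC(=O)c1cccc(Cl)c1
Why: Baeyer–Villiger oxidation in which the aryl group, pushed by two ortho-methoxy and one para-aryloxy donors, migrates rather than hydrogen; the oxidisable phenol stays masked as formate 4 until the peracid is washed out and is then freed by base-catalysed methanolysis.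

**Glutaconate partner**

Step 3
Reactants: 6 dimethyl 1,3-acetonedicarboxylate
Product: 7 dibenzyl 3-oxopentanedioate
Conditions: BnOH (2.5 equiv), DMAP (10 mol %), toluene, reflux, MeOH removed (4 Å MS in Soxhlet)
Reagents that add atoms: benzyl alcohol, OCc1ccccc1
Why: DMAP-catalysed transesterification of a β-keto ester, driven by removal of methanol; benzyl esters are chosen because they are later cleaved at the O–CH2 bond, so no nucleophile has to reach a carbonyl flanked by two ortho substituents.

Step 4
Reactants: 7 dibenzyl 3-oxopentanedioate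
Product: 8 dibenzyl penta-2,3-dienedioate (racemic allene)
Conditions: 2-chloro-1,3-dimethylimidazolinium chloride (1.2 equiv), Et3N (2.5 equiv), CH2Cl2, 0 °C
Reagents that add atoms: none
Why: Dehydration of the enol by O-activation with the chloroamidinium salt and base-induced elimination of the urea, the standard access to allene-1,3-dicarboxylates from acetonedicarboxylates, under conditions too mild to touch benzyl esters; the axial chirality (racemate) disappears in step 5.

Step 5
Reactants: 5 AB-OH; 8 dibenzyl penta-2,3-dienedioate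
Product: 9 dibenzyl (E)-3-(AB-oxy)pent-2-enedioate
Conditions: 8 (1.2 equiv), Cs2CO3 (10 mol %), MeCN, 0 °C → rt, Ar
Reagents that add atoms: none
Why: Base-catalysed oxa-Michael addition of a phenoxide to the central sp carbon of an allene-1,3-dicarboxylate, a known route to 3-aryloxyglutaconates in which the two ortho-methoxy groups of 5 hardly matter because the acceptor carbon is unencumbered; the conjugated E enol ether is expected, but either geometry serves since step 13 erases it.

**DEF phenol**

Step 6
Reactants: 10 3,4,5-trimethoxyphenol; 11 4-bromo-3,5-dimethoxybenzaldehyde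
Product: 12 3,5-dimethoxy-4-(3,4,5-trimethoxyphenoxy)benzaldehyde (EF aldehyde)
Conditions: CuI (20 mol %), picolinic acid (40 mol %), K3PO4 (2 equiv), DMSO, 105 °C, Ar
Reagents that add atoms: none
Why: Ullmann diaryl ether synthesis with reversed steric roles: the phenol is unhindered, and the bromide, though flanked by two methoxy groups, is activated by the para-formyl group (which also opens an SNAr channel), in line with classical copper couplings of 2-bromo-1,3-dimethoxyarenes with 3,5-dialkoxyphenols.

Step 7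
Reactants: 12 EF aldehyde
Product: 14 3,5-dimethoxy-4-(3,4,5-trimethoxyphenoxy)phenol (EF-OH), via EF formate 13 (not isolated)
Conditions: mCPBA (1.2 equiv), CH2Cl2, 0 °C → rt; aq. Na2SO3/NaHCO3 wash; K2CO3 (20 mol %), MeOH, rt, Ar
Reagents that add atoms: mCPBA, OOC(=O)c1cccc(Cl)c1
Why: Baeyer–Villiger oxidation of the kind that turns 3,4,5-trialkoxybenzaldehydes into the phenols, the para-oxygenated aryl group migrating; methanolysis of formate 13 gives a phenol whose OH has two ortho hydrogens.

Step 8
Reactants: 14 EF-OH; 11 4-bromo-3,5-dimethoxybenzaldehyde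
Product: 15 4-[3,5-dimethoxy-4-(3,4,5-trimethoxyphenoxy)phenoxy]-3,5-dimethoxybenzaldehyde (DEF aldehyde)
Conditions: CuI (20 mol %), picolinic acid (40 mol %), K3PO4 (2 equiv), DMSO, 105 °C, Ar
Reagents that add atoms: none
Why: Second Ullmann coupling of the same kind as step 6, an unhindered electron-rich phenoxide with the formyl-activated bromide 11; the E–O–F ether already present carries no acceptor group and is not open to exchange.

Step 9
Reactants: 15 DEF aldehyde
Product: 17 3,5-dimethoxy-4-[3,5-dimethoxy-4-(3,4,5-trimethoxyphenoxy)phenoxy]phenol (DEF-OH), via DEF formate 16 (not isolated)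
Conditions: mCPBA (1.2 equiv), CH2Cl2, 0 °C → rt; aq. Na2SO3/NaHCO3 wash; K2CO3 (20 mol %), MeOH, rt, Ar
Reagents that add atoms: mCPBA, OOC(=O)c1cccc(Cl)c1
Why: Baeyer–Villiger oxidation and formate methanolysis exactly as in step 7, with the para-aryloxy-substituted ring D migrating.

**Malonate partner**

Step 10
Reactants: 17 DEF-OH; 18 dimethyl chloromalonate
Product: 19 dimethyl 2-(DEF-oxy)malonate
Conditions: K2CO3 (1.5 equiv), acetone, reflux
Reagents that add atoms: none
Why: Williamson-type SN2 O-alkylation at the sp3 carbon of a halomalonate, a well-established way from alkoxyphenols to 2-aryloxymalonates, so the C2–O bond of the future ring C is made without any aryl halide.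

Step 11
Reactants: 19 dimethyl 2-(DEF-oxy)malonate
Product: 20 2-(DEF-oxy)malonic acid
Conditions: LiOH (4 equiv), THF–MeOH–H2O, rt; 1 M HCl, 0 °C
Reagents that add atoms: lithium hydroxide (source of the new carboxyl oxygens), [Li+].[OH-]
Why: Ordinary saponification of two unhindered aliphatic esters at room temperature; cold acidification and evaporation without heating keep the malonic acid from decarboxylating.

Step 12
Reactants: 20 2-(DEF-oxy)malonic acid
Product: 21 bis(2,4,6-trichlorophenyl) 2-(DEF-oxy)malonate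
Conditions: 2,4,6-trichlorophenol (2.1 equiv), DCC (2.1 equiv), EtOAc, 0 °C → rt; filtration, crystallisation
Reagents that add atoms: 2,4,6-trichlorophenol, Oc1c(Cl)cc(Cl)cc1Cl
Why: Carbodiimide-mediated active ester formation as in peptide chemistry, run cold and without acid chloride or Lewis acid so that neither decarboxylation nor Friedel–Crafts closure onto electron-rich ring D can intervene.

**Union and end game**

Step 13
Reactants: 9 dibenzyl (E)-3-(AB-oxy)pent-2-enedioate; 21 bis(2,4,6-trichlorophenyl) 2-(DEF-oxy)malonate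
Product: 23 dibenzyl 4,6-dihydroxy-2-(AB-oxy)-5-(DEF-oxy)benzene-1,3-dicarboxylate, via open-chain C4-acylglutaconate 22 (not isolated)
Conditions: 9, NaH (4.5 equiv), THF, 0 °C, 30 min; 21 (1.1 equiv) in THF added over 2 h, 0 °C → 50 °C; cold 1 M HCl
Reagents that add atoms: none
Why: NaH turns 9 into a delocalised dienolate whose glutaconate C2 and C4 are equivalent (the alkene geometry vanishes); C4 is acylated by 21, directly or through the acylketene that 21 forms by E1cB loss of trichlorophenoxide, to give 22, after which renewed deprotonation makes C2 nucleophilic, it attacks the remaining active ester, and the cyclohexadienone enolises irreversibly to the arene bis-phenoxide. The closest known reaction type is the [3+3] Claisen–Dieckmann cyclocondensation of acetonedicarboxylate-type C3 dinucleophiles with malonates to phloroglucinol dicarboxylates, combined with the established use of bis(2,4,6-trichlorophenyl) malonates as 1,3-dielectrophiles. Ring C closes in a 6-(enolexo)-exo-trig mode, or equivalently by 6π closure of a dienylketene if the second ester also reacts by E1cB, so the acidic malonyl C–H that would deactivate a dimethyl ester becomes an asset. No stereocentre is created. The step needs C- over O-acylation and retention of the AB-oxy group: O-acylated ketene acetals are themselves acyl donors and feed back, the central oxygen is capped as an aryl ether so no pyranone can form, aryloxide loss from the dienolate is the uphill reverse of step 5, and the only nucleofuge set loose is the weakly nucleophilic trichlorophenoxide rather than methoxide. Both acyl groups of 21 and both termini of the dienolate are equivalent, so no regiochemical question arises.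

Step 14
Reactants: 23 dibenzyl 4,6-dihydroxy-2-(AB-oxy)-5-(DEF-oxy)benzene-1,3-dicarboxylate
Product: 25 5-(AB-oxy)-2-(DEF-oxy)benzene-1,3-diol (dodecamethyl ether of the target), via isophthalic diacid 24 (not isolated)
Conditions: H2 (1 atm), 10 % Pd/C, THF–MeOH, rt; filter; 1,4-dioxane–H2O (4:1), 100 °C, Ar
Reagents that add atoms: none
Why: Hydrogenolysis of benzyl esters under neutral conditions followed by thermal protodecarboxylation, which is easy because each carboxyl-bearing carbon lies ortho and para to hydroxy groups and ortho to an aryloxy group (phloroglucinolcarboxylic acid type, ipso protonation).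

Step 15
Reactants: 25 5-(AB-oxy)-2-(DEF-oxy)benzene-1,3-diol
Product: 26 target hexamer CNP0187343.0
Conditions: BBr3 (30 equiv), CH2Cl2, −78 °C → rt, 36 h, Ar; ice–water; Sephadex LH-20 (degassed MeOH)
Reagents that add atoms: none
Why: Lewis acid ether cleavage with BBr3, in which bromide attacks the methyl carbon of the boron-complexed ether; it removes aryl methyl ethers but leaves diaryl ethers intact because neither of their carbons can undergo SN2, and the excess covers twelve ethers and two free phenols.

**Compound list**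

1 | 2,4,6-trimethoxyphenol | COc1cc(OC)c(O)c(OC)c1 | starting material
2 | 4-bromo-2,6-dimethoxybenzaldehyde | COc1cc(Br)cc(OC)c1C=O | starting material
3 | 2,6-dimethoxy-4-(2,4,6-trimethoxyphenoxy)benzaldehyde | COc1cc(OC)c(Oc2cc(OC)c(C=O)c(OC)c2)c(OC)c1 | intermediate
4 | 2,6-dimethoxy-4-(2,4,6-trimethoxyphenoxy)phenyl formate | COc1cc(OC)c(Oc2cc(OC)c(OC=O)c(OC)c2)c(OC)c1 | intermediate
5 | 2,6-dimethoxy-4-(2,4,6-trimethoxyphenoxy)phenol (AB-OH) | COc1cc(OC)c(Oc2cc(OC)c(O)c(OC)c2)c(OC)c1 | intermediate
6 | dimethyl 1,3-acetonedicarboxylate | COC(=O)CC(=O)CC(=O)OC | starting material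
7 | dibenzyl 3-oxopentanedioate | O=C(CC(=O)OCc1ccccc1)CC(=O)OCc2ccccc2 | intermediate
8 | dibenzyl penta-2,3-dienedioate (racemic) | O=C(OCc1ccccc1)C=C=CC(=O)OCc2ccccc2 | intermediate
9 | dibenzyl (E)-3-(AB-oxy)pent-2-enedioate | O=C(OCc1ccccc1)/C=C(/Oc2c(OC)cc(Oc3c(OC)cc(OC)cc3OC)cc2OC)CC(=O)OCc4ccccc4 | intermediate
10 | 3,4,5-trimethoxyphenol | COc1cc(O)cc(OC)c1OC | starting material
11 | 4-bromo-3,5-dimethoxybenzaldehyde | COc1cc(C=O)cc(OC)c1Br | starting material
12 | 3,5-dimethoxy-4-(3,4,5-trimethoxyphenoxy)benzaldehyde | COc1cc(C=O)cc(OC)c1Oc2cc(OC)c(OC)c(OC)c2 | intermediate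
13 | 3,5-dimethoxy-4-(3,4,5-trimethoxyphenoxy)phenyl formate | COc1cc(OC=O)cc(OC)c1Oc2cc(OC)c(OC)c(OC)c2 | intermediate
14 | 3,5-dimethoxy-4-(3,4,5-trimethoxyphenoxy)phenol (EF-OH) | COc1cc(O)cc(OC)c1Oc2cc(OC)c(OC)c(OC)c2 | intermediate
15 | 4-[3,5-dimethoxy-4-(3,4,5-trimethoxyphenoxy)phenoxy]-3,5-dimethoxybenzaldehyde | COc1cc(C=O)cc(OC)c1Oc2cc(OC)c(Oc3cc(OC)c(OC)c(OC)c3)c(OC)c2 | intermediate
16 | 4-[3,5-dimethoxy-4-(3,4,5-trimethoxyphenoxy)phenoxy]-3,5-dimethoxyphenyl formate | COc1cc(OC=O)cc(OC)c1Oc2cc(OC)c(Oc3cc(OC)c(OC)c(OC)c3)c(OC)c2 | intermediate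
17 | 3,5-dimethoxy-4-[3,5-dimethoxy-4-(3,4,5-trimethoxyphenoxy)phenoxy]phenol (DEF-OH) | COc1cc(O)cc(OC)c1Oc2cc(OC)c(Oc3cc(OC)c(OC)c(OC)c3)c(OC)c2 | intermediate
18 | dimethyl chloromalonate | COC(=O)C(Cl)C(=O)OC | starting material
19 | dimethyl 2-(DEF-oxy)malonate | COC(=O)C(Oc1cc(OC)c(Oc2cc(OC)c(Oc3cc(OC)c(OC)c(OC)c3)c(OC)c2)c(OC)c1)C(=O)OC | intermediate
20 | 2-(DEF-oxy)malonic acid | OC(=O)C(Oc1cc(OC)c(Oc2cc(OC)c(Oc3cc(OC)c(OC)c(OC)c3)c(OC)c2)c(OC)c1)C(=O)O | intermediate
21 | bis(2,4,6-trichlorophenyl) 2-(DEF-oxy)malonate | O=C(Oc1c(Cl)cc(Cl)cc1Cl)C(Oc2cc(OC)c(Oc3cc(OC)c(Oc4cc(OC)c(OC)c(OC)c4)c(OC)c3)c(OC)c2)C(=O)Oc5c(Cl)cc(Cl)cc5Cl | intermediate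
22 | dibenzyl 3-(AB-oxy)-4-[2-(DEF-oxy)-3-oxo-3-(2,4,6-trichlorophenoxy)propanoyl]pent-2-enedioate (present as sodium enolate, stereo-elements undefined) | O=C(OCc1ccccc1)C=C(Oc2c(OC)cc(Oc3c(OC)cc(OC)cc3OC)cc2OC)C(C(=O)OCc4ccccc4)C(=O)C(Oc5cc(OC)c(Oc6cc(OC)c(Oc7cc(OC)c(OC)c(OC)c7)c(OC)c6)c(OC)c5)C(=O)Oc8c(Cl)cc(Cl)cc8Cl | intermediate
23 | dibenzyl 4,6-dihydroxy-2-(AB-oxy)-5-(DEF-oxy)benzene-1,3-dicarboxylate | COc1cc(OC)c(Oc2cc(OC)c(Oc3c(C(=O)OCc4ccccc4)c(O)c(Oc5cc(OC)c(Oc6cc(OC)c(Oc7cc(OC)c(OC)c(OC)c7)c(OC)c6)c(OC)c5)c(O)c3C(=O)OCc8ccccc8)c(OC)c2)c(OC)c1 | intermediate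
24 | 4,6-dihydroxy-2-(AB-oxy)-5-(DEF-oxy)benzene-1,3-dicarboxylic acid | COc1cc(OC)c(Oc2cc(OC)c(Oc3c(C(=O)O)c(O)c(Oc4cc(OC)c(Oc5cc(OC)c(Oc6cc(OC)c(OC)c(OC)c6)c(OC)c5)c(OC)c4)c(O)c3C(=O)O)c(OC)c2)c(OC)c1 | intermediate
25 | 5-(AB-oxy)-2-(DEF-oxy)benzene-1,3-diol | COc1cc(OC)c(Oc2cc(OC)c(Oc3cc(O)c(Oc4cc(OC)c(Oc5cc(OC)c(Oc6cc(OC)c(OC)c(OC)c6)c(OC)c5)c(OC)c4)c(O)c3)c(OC)c2)c(OC)c1 | intermediate
26 | CNP0187343.0 (achiral hexamer, 14 OH) | Oc1cc(O)c(Oc2cc(O)c(Oc3cc(O)c(Oc4cc(O)c(Oc5cc(O)c(Oc6cc(O)c(O)c(O)c6)c(O)c5)c(O)c4)c(O)c3)c(O)c2)c(O)c1 | target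

Total step count: 15. Longest linear sequence: 10 steps (steps 6 to 15).

**Steps most likely to fail**

1. **Step 13.**
   - What may go wrong: proton transfer from the very acidic active malonate to the dienolate may outrun C-acylation, so that the ketene derived from 21 condenses with itself. Retro-Michael expulsion of the AB-oxide and stalling at the open-chain stage are the other failure processes.
   - Fallback (sets out from 5 and 17, rejoins at 26): ring C is taken from a bought arene and both of its ethers are made by coupling. Phenol 5 is coupled with 2 under the conditions of step 1 to 4-(AB-oxy)-2,6-dimethoxybenzaldehyde F1. Baeyer–Villiger oxidation as in step 2 gives the ABC formate F2, and methanolysis gives the hindered ABC phenol F3. In parallel, 17 is converted with Tf2O/pyridine into the DEF triflate F4. Palladium-catalysed Miyaura-type borylation with tetrahydroxydiboron (XPhos Pd G2, KOAc, EtOH, 80 °C) then gives the DEF boronic acid F5. Chan–Lam coupling of F3 with F5 (Cu(OAc)2, pyridine, 4 Å MS, CH2Cl2, air, rt) tolerates 2,6-disubstituted phenols and gives the tetradecamethyl ether of the hexamer F6. BBr3 as in step 15 converts F6 into 26.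

2. **Step 8** (step 6 carries the same risk).
   - What may go wrong: substitution at a C–Br bond flanked by two methoxy groups may be so slow that hydrodebromination and base-induced degradation of the aldehyde win.
   - Fallback (sets out from 14, rejoins at 15): the polarity of the coupling is reversed, so that the new C–O bond forms at the unhindered carbon. Phenol 14 is turned with Tf2O/pyridine into the EF triflate F7 and borylated as above to the EF boronic acid F8. F8 is joined by Chan–Lam coupling to the hindered phenol oxygen of purchased syringaldehyde F9, which gives 15 directly.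

3. **Step 15.**
   - What may go wrong: partly demethylated borates may precipitate and stop the cleavage short. The free polyphenol may also oxidise in air during chromatography.
   - Fallback (sets out from 25, rejoins at 26): the crude BBr3 product is not isolated as the phenol. It is peracetylated (Ac2O, pyridine) to the tetradecaacetate F10, which is stable, separable on silica from under-demethylated material (this can be resubmitted) and storable. Acid-catalysed methanolysis (HCl in degassed MeOH, rt, Ar) then releases 26 without ever forming a phenoxide.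

**Further compounds**

F1 | step 13 | 4-[2,6-dimethoxy-4-(2,4,6-trimethoxyphenoxy)phenoxy]-2,6-dimethoxybenzaldehyde | COc1cc(OC)c(Oc2cc(OC)c(Oc3cc(OC)c(C=O)c(OC)c3)c(OC)c2)c(OC)c1
F2 | step 13 | 4-[2,6-dimethoxy-4-(2,4,6-trimethoxyphenoxy)phenoxy]-2,6-dimethoxyphenyl formate | COc1cc(OC)c(Oc2cc(OC)c(Oc3cc(OC)c(OC=O)c(OC)c3)c(OC)c2)c(OC)c1
F3 | step 13 | 4-[2,6-dimethoxy-4-(2,4,6-trimethoxyphenoxy)phenoxy]-2,6-dimethoxyphenol | COc1cc(OC)c(Oc2cc(OC)c(Oc3cc(OC)c(O)c(OC)c3)c(OC)c2)c(OC)c1
F4 | step 13 | DEF triflate (trifluoromethanesulfonate of 17) | COc1cc(OS(=O)(=O)C(F)(F)F)cc(OC)c1Oc2cc(OC)c(Oc3cc(OC)c(OC)c(OC)c3)c(OC)c2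
F5 | step 13 | DEF boronic acid | COc1cc(B(O)O)cc(OC)c1Oc2cc(OC)c(Oc3cc(OC)c(OC)c(OC)c3)c(OC)c2
F6 | step 13 | tetradecamethyl ether of the hexamer | COc1cc(OC)c(Oc2cc(OC)c(Oc3cc(OC)c(Oc4cc(OC)c(Oc5cc(OC)c(Oc6cc(OC)c(OC)c(OC)c6)c(OC)c5)c(OC)c4)c(OC)c3)c(OC)c2)c(OC)c1
F7 | step 8 | EF triflate (trifluoromethanesulfonate of 14) | COc1cc(OS(=O)(=O)C(F)(F)F)cc(OC)c1Oc2cc(OC)c(OC)c(OC)c2
F8 | step 8 | EF boronic acid | COc1cc(B(O)O)cc(OC)c1Oc2cc(OC)c(OC)c(OC)c2
F9 | step 8 | syringaldehyde (purchased) | COc1cc(C=O)cc(OC)c1O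
F10 | step 15 | tetradecaacetate of the target | CC(=O)Oc1cc(OC(C)=O)c(Oc2cc(OC(C)=O)c(Oc3cc(OC(C)=O)c(Oc4cc(OC(C)=O)c(Oc5cc(OC(C)=O)c(Oc6cc(OC(C)=O)c(OC(C)=O)c(OC(C)=O)c6)c(OC(C)=O)c5)c(OC(C)=O)c4)c(OC(C)=O)c3)c(OC(C)=O)c2)c(OC(C)=O)c1
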